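**Retrosynthetic overview**
1. Assumption: the SMILES is read as an achiral ester with a 40-carbon acyl chain (C48H88O3). There is no stereocentre, so no enantiomer has to be set or resolved.
2. No ring is formed: the only ring (the para-phenol) is bought in tyrosol 1. The ester C–O bond is made first, on soluble 10-bromodecanoic acid 2, giving bromo ester 3 with the phenol left free.
3. The wax tail comes from triacontan-1-ol 4 via bromide 5 and Grignard reagent 6.
4. Key disconnection: the C10–C11 C(sp3)–C(sp3) bond of the C40 chain, made last by Cu-catalysed coupling of 6 with 3 (masked in the flask as magnesium phenoxide 7), giving phenoxide 8 and, on work-up, target 9.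
5. This replaces the obvious "make tetracontanoic acid, then esterify protected tyrosol" plan: the almost insoluble C40 acid is never made and no protecting group is used.

**Route**

Step 1
Reactants: 1 tyrosol, 4-(2-hydroxyethyl)phenol (1.5 equiv); 2 10-bromodecanoic acid
Product: 3 2-(4-hydroxyphenyl)ethyl 10-bromodecanoate
Conditions: immobilised Candida antarctica lipase B, 4 Å MS, 2-methyl-2-butanol, 50 °C; excess 1 removed by water wash
Reagents that add atoms: none
Why: Lipase-catalysed chemoselective esterification: CAL-B acylates only the primary aliphatic OH, phenols are not substrates, the sieves remove water to drive the equilibrium, and no stereocentre is formed.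

Step 2
Reactants: 4 triacontan-1-ol
Product: 5 1-bromotriacontane
Conditions: CBr4, PPh3, THF/CH2Cl2, 40 °C; filtration through silica with hot heptane
Reagents that add atoms: carbon tetrabromide, BrC(Br)(Br)Br
Why: Appel reaction: SN2 displacement of the alkoxyphosphonium by bromide at an unhindered primary carbon, run warm so the wax alcohol stays dissolved; no stereocentre is involved.

Step 3
Reactants: 3 2-(4-hydroxyphenyl)ethyl 10-bromodecanoate; 5 1-bromotriacontane
Product: 9 2-(4-hydroxyphenyl)ethyl tetracontanoate, via triacontylmagnesium bromide 6 (not isolated), via bromo ester chloromagnesium phenoxide 7 (not isolated), via coupled ester chloromagnesium phenoxide 8 (not isolated)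
Conditions: 5, Mg, I2 (cat.), THF, 55 °C (gives 6, kept at 40 °C); 3, i-PrMgCl (1.0 equiv), THF, −20 °C (gives 7); then NMP (4 equiv), Li2CuCl4 (3 mol %), slow addition of 6 (1.4 equiv), 15–20 °C; 1 M HCl, 0 °C
Reagents that add atoms: none
Why: Kochi–Cahiez copper-catalysed C(sp3)–C(sp3) Grignard cross-coupling: with catalytic Li2CuCl4 and NMP the primary Grignard displaces the primary bromide much faster than it adds to an ester, the phenol is masked beforehand as the inert magnesium phenoxide by exactly one equivalent of i-PrMgCl, and no stereocentre is formed.

**Compound list**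
1 | tyrosol, 4-(2-hydroxyethyl)phenol | OCCc1ccc(O)cc1 | starting material
2 | 10-bromodecanoic acid | OC(=O)CCCCCCCCCBr | starting material
3 | 2-(4-hydroxyphenyl)ethyl 10-bromodecanoate | BrCCCCCCCCCC(=O)OCCc1ccc(O)cc1 | intermediate
4 | triacontan-1-ol | CCCCCCCCCCCCCCCCCCCCCCCCCCCCCCO | starting material
5 | 1-bromotriacontane | CCCCCCCCCCCCCCCCCCCCCCCCCCCCCCBr | intermediate
6 | triacontylmagnesium bromide | CCCCCCCCCCCCCCCCCCCCCCCCCCCCCC[Mg]Br | intermediate
7 | chloromagnesium 4-[2-(10-bromodecanoyloxy)ethyl]phenoxide | BrCCCCCCCCCC(=O)OCCc1ccc(O[Mg]Cl)cc1 | intermediate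
8 | chloromagnesium 4-[2-(tetracontanoyloxy)ethyl]phenoxide | CCCCCCCCCCCCCCCCCCCCCCCCCCCCCCCCCCCCCCCC(=O)OCCc1ccc(O[Mg]Cl)cc1 | intermediate
9 | 2-(4-hydroxyphenyl)ethyl tetracontanoate | CCCCCCCCCCCCCCCCCCCCCCCCCCCCCCCCCCCCCCCC(=O)OCCc1ccc(O)cc1 | target

**Totals**
Total step count: 3. Longest linear sequence: 2 (step 1 then step 3, or step 2 then step 3).

**Steps most likely to fail, with fallbacks**

Step 3 is the riskiest. The C30 Grignard reagent may form sluggishly, give Wurtz dimer, precipitate, or attack the ester. The fallback sets out from 5 and comes back at 9, and it gives up the organomagnesium reagent in favour of a B-alkyl Suzuki–Miyaura coupling of the same two carbons. Bromide 5 is dehydrobrominated (t-BuOK, THF, 50 °C) to triacont-1-ene F1. Hydroboration with 9-BBN dimer (THF, 50 °C) gives 9-triacontyl-9-borabicyclo[3.3.1]nonane F2. Without isolation this is coupled with bromo ester 3 (Pd(OAc)2, PCy3, K3PO4·H2O, THF, 40 °C). The alkylborane is not nucleophilic towards the ester and the conditions tolerate the free phenol, so 9 is obtained directly.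

Step 1 is next. The enzymatic esterification may stall, or the bromo acid may be a poor lipase substrate. The fallback sets out from 2 and comes back at 3, and it replaces the enzymatic equilibrium by a kinetic acylation. Oxalyl chloride with catalytic DMF in CH2Cl2 converts 2 into 10-bromodecanoyl chloride F3. This is added to 1 in dimethyl carbonate (or THF) at room temperature with no base. Under these neutral conditions the aliphatic alcohol is acylated far faster than the phenol, giving 3.

Step 2 is the least risky. The wax alcohol may convert incompletely, and Ph3PO may be hard to remove from the waxy bromide. The fallback sets out from 4 and comes back at 5 by a two-stage activation and displacement. TsCl in pyridine/CHCl3 at 40 °C gives triacontyl 4-methylbenzenesulfonate F4, which crystallises. LiBr in refluxing 2-butanone (SN2) then converts it into 5.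

**Further compounds**
F1 | step 3 | triacont-1-ene | C=CCCCCCCCCCCCCCCCCCCCCCCCCCCCC
F2 | step 3 | 9-triacontyl-9-borabicyclo[3.3.1]nonane | CCCCCCCCCCCCCCCCCCCCCCCCCCCCCCB1C2CCCC1CCC2
F3 | step 1 | 10-bromodecanoyl chloride | ClC(=O)CCCCCCCCCBr
F4 | step 2 | triacontyl 4-methylbenzenesulfonate | CCCCCCCCCCCCCCCCCCCCCCCCCCCCCCOS(=O)(=O)c1ccc(C)cc1
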